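**Strategy.** Ring D is grown onto ring A, so two hindered arenes never have to be coupled. Ring D carries CO2CH3 on C5'' para to OCH3 on C2''. C1'', the carbon bonded to flavone C6, sits ortho to that methoxy carbon. This is the 1,2,4-pattern left when a 2-pyranone-5-carboxylate takes up a ketene acetal. One thermal operation joins C1''–C6'' and C2''–C3'', expels CO2 and methanol, and delivers the crowded biaryl with methyl ether and ester already in place. The precursor is ArCH=C(OCH3)2, where Ar is a symmetric phloroglucinol ring with benzyl on the para oxygen and isopropyl on both ortho oxygens. The para oxygen later becomes O1, which fixes the 6-aryl regiochemistry.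

Key step: step 6

Assumption: rotation about the C6–C1'' axis (three oxygen substituents and one hydrogen ortho to it) is taken to be fast at room temperature, in keeping with a target drawn without axial descriptor. Compounds 8, 11, 12 and 18 are racemic, and their sp3 centres are erased later.

Step 1
Reactants: 1 2,4,6-trihydroxybenzaldehyde
Product: 2 4-(benzyloxy)-2,6-dihydroxybenzaldehyde
Conditions: BnBr (1.0 equiv), KHCO3 (1.2 equiv), DMF, rt → 40 °C
Reagents that add atoms: benzyl bromide, BrCc1ccccc1
Why: Williamson etherification with one equivalent of halide and a bicarbonate base should alkylate the 4-OH only, because it is the most acidic hydroxyl (para to CHO) while the two ortho hydroxyls are flanked by the formyl group and hydrogen-bonded to it.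

Step 2
Reactants: 2 4-(benzyloxy)-2,6-dihydroxybenzaldehyde
Product: 3 4-(benzyloxy)-2,6-diisopropoxybenzaldehyde
Conditions: i-PrBr (5 equiv), K2CO3 (4 equiv), DMF, 70 °C
Reagents that add atoms: 2-bromopropane, CC(C)Br
Why: A forcing Williamson etherification (excess secondary bromide, carbonate, warm DMF) overcomes the hydrogen bonding of the two remaining hydroxyls, and the non-enolisable aldehyde and the benzyl ether are inert to the base.

Step 3
Reactants: 4 chlorodiphenylphosphine; 5 trimethyl orthoformate
Product: 6 (dimethoxymethyl)diphenylphosphine oxide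
Conditions: neat, 5 in excess, 0 → 60 °C, N2
Reagents that add atoms: none
Why: In this Michaelis–Arbuzov-type reaction, chloride/methoxide exchange gives methyl diphenylphosphinite and a dimethoxycarbenium ion, phosphorus captures the cation, and chloride demethylates the phosphonium salt to the phosphine oxide.

Step 4
Reactants: 3 4-(benzyloxy)-2,6-diisopropoxybenzaldehyde; 6 (dimethoxymethyl)diphenylphosphine oxide
Product: 8 {2-[4-(benzyloxy)-2,6-diisopropoxyphenyl]-2-hydroxy-1,1-dimethoxyethyl}diphenylphosphine oxide (racemic), via lithiated phosphine oxide 7 (not isolated)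
Conditions: 6 (1.3 equiv), LiN(i-Pr)2 (1.3 equiv), THF, −100 °C; then 3, −100 → −78 °C; aq NH4Cl
Reagents that add atoms: none
Why: In this Horner–Wittig addition the carbanion, kept below its decomposition temperature, adds to the non-enolisable aldehyde, and lithium holds the β-oxido phosphine oxide, so the racemic adduct can be isolated and crystallised as the last purification point before the sensitive alkene; its stereocentre disappears in step 5.

Step 5
Reactants: 8 {2-[4-(benzyloxy)-2,6-diisopropoxyphenyl]-2-hydroxy-1,1-dimethoxyethyl}diphenylphosphine oxide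
Product: 9 5-(benzyloxy)-2-(2,2-dimethoxyethenyl)-1,3-diisopropoxybenzene
Conditions: KOt-Bu (1.2 equiv), THF, 0 °C → rt; pentane, filtration, no chromatography
Reagents that add atoms: none
Why: In this Horner–Wittig elimination the potassium alkoxide attacks phosphorus and syn-eliminates diphenylphosphinate, there is no alkene geometry to control because the acetal carbon bears two identical methoxy groups, and filtering off the salt keeps the acid-sensitive ketene acetal away from silica gel.

Step 6
Reactants: 9 5-(benzyloxy)-2-(2,2-dimethoxyethenyl)-1,3-diisopropoxybenzene; 10 methyl coumalate (methyl 2-oxo-2H-pyran-5-carboxylate)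
Product: 13 methyl 3-[4-(benzyloxy)-2,6-diisopropoxyphenyl]-4-methoxybenzoate, via bridged lactone cycloadduct 11 (not isolated), via dimethoxycyclohexadiene ester 12 (not isolated)
Conditions: 10 (2 equiv), xylenes, 130 °C, N2 sweep, base-washed glassware; then p-TsOH (cat.), rt
Reagents that add atoms: none
Why: The electron-rich alkene of 9 and the electron-poor diene C3=C4–C5=C6 of 10 combine in an inverse-electron-demand Diels–Alder reaction in which the nucleophilic, aryl-bearing carbon of 9 bonds to C6 of 10 (future C1''–C6'') slightly ahead of the union of the acetal carbon with C3 (future C2''–C3''), a concerted but asynchronous suprafacial [4+2] closure giving the 2-oxabicyclo[2.2.2]octenone 11. Retro-[4+2] loss of the lactone bridge as CO2 leaves cyclohexadiene 12, and acid-assisted ionisation of its ketal followed by loss of the hydrogen on C1'' expels methanol and aromatises ring D. The closest known reaction type is the benzannulation of methyl coumalate and related 2-pyranones with ketene acetals and enol ethers to para-alkoxybenzoates. Ring D is closed by an intermolecular [4+2] cycloaddition (four carbons from 10, two from 9), and no stereocentre survives, since the three sp3 centres of 11 and the one of 12 are flattened on aromatisation, so endo/exo selectivity is irrelevant. The only selectivity needed is orientation, and it is secured by matched polarisation: C6 of 10 is the diene terminus activated by both the ring carbonyl and the C5 ester, and the β-carbon of 9 carries the largest HOMO coefficient, which places OCH3 para and the aryl group meta to CO2CH3. In 9 the isopropyl groups point away from the alkene, so the β-carbon is flanked only by two oxygen atoms, and the two identical methoxy groups mean that aromatisation can leave nothing but a methyl ether.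

Step 7
Reactants: 13 methyl 3-[4-(benzyloxy)-2,6-diisopropoxyphenyl]-4-methoxybenzoate
Product: 14 methyl 3-(4-hydroxy-2,6-diisopropoxyphenyl)-4-methoxybenzoate
Conditions: H2 (1 atm), 10% Pd/C, EtOAc–MeOH, rt
Reagents that add atoms: none
Why: Catalytic hydrogenolysis cleaves only the benzylic C–O bond, leaving the isopropyl ethers, methyl ether and ester untouched, and so unmasks the single oxygen that is to become O1.

Step 8
Reactants: 14 methyl 3-(4-hydroxy-2,6-diisopropoxyphenyl)-4-methoxybenzoate
Product: 15 methyl 3-(3-formyl-4-hydroxy-2,6-diisopropoxyphenyl)-4-methoxybenzoate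
Conditions: MgCl2, Et3N, (CH2O)n, MeCN, reflux; dilute HCl work-up
Reagents that add atoms: formaldehyde (as paraformaldehyde), C=O
Why: In this magnesium-mediated ortho-formylation (Casnati–Skattebøl reaction) the magnesium phenoxide delivers formaldehyde to the ortho carbon and a second formaldehyde oxidises the hydroxymethyl stage by hydride transfer; the two ortho positions are equivalent by symmetry, the para position is blocked, and the ester tolerates the mild base.

Step 9
Reactants: 15 methyl 3-(3-formyl-4-hydroxy-2,6-diisopropoxyphenyl)-4-methoxybenzoate; 16 1-ethynyl-4-isopropoxybenzene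
Product: 18 methyl 3-{4-hydroxy-3-[1-hydroxy-3-(4-isopropoxyphenyl)prop-2-yn-1-yl]-2,6-diisopropoxyphenyl}-4-methoxybenzoate (racemic), via alkynylmagnesium bromide 17 (not isolated)
Conditions: 16 (2.5 equiv), EtMgBr (2.3 equiv), THF, 0 → 40 °C; then 15, 0 °C → rt; aq NH4Cl at 0 °C, crude carried on
Reagents that add atoms: none
Why: In this 1,2-addition of an alkynyl Grignard reagent the first equivalent forms a magnesium phenoxide that chelates and activates the formyl group and the second adds to it; the magnesium acetylide is preferred to the lithium one because it leaves the methyl ester, already deactivated by its para methoxy group, untouched at these temperatures, and the racemic carbinol centre is removed in step 10.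

Step 10
Reactants: 18 methyl 3-{4-hydroxy-3-[1-hydroxy-3-(4-isopropoxyphenyl)prop-2-yn-1-yl]-2,6-diisopropoxyphenyl}-4-methoxybenzoate
Product: 19 methyl 3-{4-hydroxy-2,6-diisopropoxy-3-[3-(4-isopropoxyphenyl)prop-2-ynoyl]phenyl}-4-methoxybenzoate
Conditions: activated MnO2 (excess), CH2Cl2, rt
Reagents that add atoms: none
Why: MnO2 oxidation of a doubly activated (benzylic and propargylic) alcohol runs under neutral heterogeneous conditions that avoid ionisation of the electron-rich carbinol and spare the phenol, ethers and ester.

Step 11
Reactants: 19 methyl 3-{4-hydroxy-2,6-diisopropoxy-3-[3-(4-isopropoxyphenyl)prop-2-ynoyl]phenyl}-4-methoxybenzoate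
Product: 21 methyl 3-[5,7-diisopropoxy-2-(4-isopropoxyphenyl)-4-oxo-4H-chromen-6-yl]-4-methoxybenzoate, via diethylamino enone 20 (not isolated)
Conditions: Et2NH (5 equiv), MeOH, rt → 55 °C
Reagents that add atoms: none
Why: Aza-Michael addition of the amine to the ynone gives enaminone 20, whose β-carbon is attacked by the phenol in a 6-endo-trig addition–elimination that returns the amine; this path shuts off the 5-exo-dig closure to an aurone, and because only the oxygen para to the biaryl bond is free, the aryl group can end up only on C6.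

Step 12
Reactants: 21 methyl 3-[5,7-diisopropoxy-2-(4-isopropoxyphenyl)-4-oxo-4H-chromen-6-yl]-4-methoxybenzoate
Product: 22 methyl 3-[5,7-dihydroxy-2-(4-hydroxyphenyl)-4-oxo-4H-chromen-6-yl]-4-methoxybenzoate (target)
Conditions: BCl3 (8 equiv), CH2Cl2, −78 → 0 °C; then H2O
Reagents that add atoms: none
Why: In this Lewis-acid ether cleavage the boron-complexed isopropyl ethers lose their secondary alkyl group to chloride by a carbocation-like path that is closed to the ring D methyl ether and the methyl ester, and the cold aprotic medium avoids a Wessely–Moser ring opening that would scramble the 6- and 8-aryl isomers.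

**Compound list**
1 | 2,4,6-trihydroxybenzaldehyde | O=Cc1c(O)cc(O)cc1O | starting material
2 | 4-(benzyloxy)-2,6-dihydroxybenzaldehyde | O=Cc1c(O)cc(OCc2ccccc2)cc1O | intermediate
3 | 4-(benzyloxy)-2,6-diisopropoxybenzaldehyde | O=Cc1c(OC(C)C)cc(OCc2ccccc2)cc1OC(C)C | intermediate
4 | chlorodiphenylphosphine | ClP(c1ccccc1)c1ccccc1 | starting material
5 | trimethyl orthoformate | COC(OC)OC | starting material
6 | (dimethoxymethyl)diphenylphosphine oxide | COC(OC)P(=O)(c1ccccc1)c1ccccc1 | intermediate
7 | [dimethoxy(diphenylphosphoryl)methyl]lithium | [Li]C(OC)(OC)P(=O)(c1ccccc1)c1ccccc1 | intermediate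
8 | {2-[4-(benzyloxy)-2,6-diisopropoxyphenyl]-2-hydroxy-1,1-dimethoxyethyl}diphenylphosphine oxide (racemic) | COC(OC)(C(O)c1c(OC(C)C)cc(OCc2ccccc2)cc1OC(C)C)P(=O)(c1ccccc1)c1ccccc1 | intermediate
9 | 5-(benzyloxy)-2-(2,2-dimethoxyethenyl)-1,3-diisopropoxybenzene | COC(OC)=Cc1c(OC(C)C)cc(OCc2ccccc2)cc1OC(C)C | intermediate
10 | methyl coumalate | COC(=O)C1=COC(=O)C=C1 | starting material
11 | methyl 7-[4-(benzyloxy)-2,6-diisopropoxyphenyl]-8,8-dimethoxy-3-oxo-2-oxabicyclo[2.2.2]oct-5-ene-6-carboxylate (racemic, configuration at C7 not controlled, all centres erased in the same step) | COC(=O)C1=CC2C(=O)OC1C(c3c(OC(C)C)cc(OCc4ccccc4)cc3OC(C)C)C2(OC)OC | intermediate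
12 | methyl 3-[4-(benzyloxy)-2,6-diisopropoxyphenyl]-4,4-dimethoxycyclohexa-1,5-diene-1-carboxylate (racemic) | COC(=O)C1=CC(c2c(OC(C)C)cc(OCc3ccccc3)cc2OC(C)C)C(OC)(OC)C=C1 | intermediate
13 | methyl 3-[4-(benzyloxy)-2,6-diisopropoxyphenyl]-4-methoxybenzoate | COC(=O)c1ccc(OC)c(-c2c(OC(C)C)cc(OCc3ccccc3)cc2OC(C)C)c1 | intermediate
14 | methyl 3-(4-hydroxy-2,6-diisopropoxyphenyl)-4-methoxybenzoate | COC(=O)c1ccc(OC)c(-c2c(OC(C)C)cc(O)cc2OC(C)C)c1 | intermediate
15 | methyl 3-(3-formyl-4-hydroxy-2,6-diisopropoxyphenyl)-4-methoxybenzoate | COC(=O)c1ccc(OC)c(-c2c(OC(C)C)cc(O)c(C=O)c2OC(C)C)c1 | intermediate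
16 | 1-ethynyl-4-isopropoxybenzene | C#Cc1ccc(OC(C)C)cc1 | starting material
17 | bromo[(4-isopropoxyphenyl)ethynyl]magnesium | CC(C)Oc1ccc(C#C[Mg]Br)cc1 | intermediate
18 | methyl 3-{4-hydroxy-3-[1-hydroxy-3-(4-isopropoxyphenyl)prop-2-yn-1-yl]-2,6-diisopropoxyphenyl}-4-methoxybenzoate (racemic) | COC(=O)c1ccc(OC)c(-c2c(OC(C)C)cc(O)c(C(O)C#Cc3ccc(OC(C)C)cc3)c2OC(C)C)c1 | intermediate
19 | methyl 3-{4-hydroxy-2,6-diisopropoxy-3-[3-(4-isopropoxyphenyl)prop-2-ynoyl]phenyl}-4-methoxybenzoate | COC(=O)c1ccc(OC)c(-c2c(OC(C)C)cc(O)c(C(=O)C#Cc3ccc(OC(C)C)cc3)c2OC(C)C)c1 | intermediate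
20 | methyl 3-{3-[(E)-3-(diethylamino)-3-(4-isopropoxyphenyl)prop-2-enoyl]-4-hydroxy-2,6-diisopropoxyphenyl}-4-methoxybenzoate (push–pull alkene, geometry labile) | COC(=O)c1ccc(OC)c(-c2c(OC(C)C)cc(O)c(C(=O)/C=C(/N(CC)CC)c3ccc(OC(C)C)cc3)c2OC(C)C)c1 | intermediate
21 | methyl 3-[5,7-diisopropoxy-2-(4-isopropoxyphenyl)-4-oxo-4H-chromen-6-yl]-4-methoxybenzoate | COC(=O)c1ccc(OC)c(-c2c(OC(C)C)cc3oc(-c4ccc(OC(C)C)cc4)cc(=O)c3c2OC(C)C)c1 | intermediate
22 | methyl 3-[5,7-dihydroxy-2-(4-hydroxyphenyl)-4-oxo-4H-chromen-6-yl]-4-methoxybenzoate | COC(=O)c1ccc(OC)c(-c2c(O)cc3oc(-c4ccc(O)cc4)cc(=O)c3c2O)c1 | target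

**Total steps:** 12. **Longest linear sequence:** 11 (from 1 through steps 1, 2 and 4–12). Step 3 is a one-step side branch.

**Steps most likely to fail**

**1. Step 6.**
- *What may go wrong:* Bond formation at the β-carbon has to occur next to a di-ortho-substituted aryl ring, so the cycloaddition may be too slow. Over long heating, protonation of the ketene acetal, methanol addition to it, and self-condensation of the pyranone could then consume both partners. The first C–C bond could also form without the second, ending in ring-opened Michael-type material.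
- *Fallback (sets out from 3, returns at 13):*
  - Pinnick oxidation (NaClO2, NaH2PO4, 2-methyl-2-butene, t-BuOH–H2O) should give 4-(benzyloxy)-2,6-diisopropoxybenzoic acid F1.
  - Base-mediated decarboxylative iodination (I2, K3PO4, MeCN, 100 °C) suits such electron-rich ortho-alkoxybenzoic acids and should give 5-(benzyloxy)-2-iodo-1,3-diisopropoxybenzene F2.
  - Suzuki–Miyaura coupling of F2 with commercial [2-methoxy-5-(methoxycarbonyl)phenyl]boronic acid (Pd(OAc)2, SPhos, K3PO4, toluene–H2O, 100 °C) then makes the C6–C1'' bond directly and gives 13.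

**2. Step 4.**
- *What may go wrong:* The lithiated acetal carbanion may decay before it adds to the hindered, electron-rich aldehyde. The addition may also reverse once the potassium alkoxide is formed in step 5.
- *Fallback (sets out from 3, returns at 9, which is formed in the flask under the conditions of step 6):*
  - Van Leusen reductive cyanation (TosMIC, KOt-Bu, DME, −40 °C, then MeOH, reflux) should give 2-[4-(benzyloxy)-2,6-diisopropoxyphenyl]acetonitrile F3.
  - A Pinner reaction (HCl generated from AcCl in MeOH–Et2O, 0 °C) should give methyl 2-[4-(benzyloxy)-2,6-diisopropoxyphenyl]acetimidate hydrochloride F4.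
  - Methanolysis of the salt in dry MeOH at rt should give the bench-stable orthoester 5-(benzyloxy)-1,3-diisopropoxy-2-(2,2,2-trimethoxyethyl)benzene F5.
  - Heated with 10 in xylenes at 140 °C with catalytic pivalic acid, as in the first stage of a Johnson–Claisen rearrangement, F5 should shed methanol to 9, which 10 traps at once.

**3. Step 9.**
- *What may go wrong:* Addition may be slow, because the aldehyde is deactivated by its ortho phenoxide and two alkoxy donors. On warming, attack at the ester may compete. The electron-rich benzylic alcohol may also ionise to an ortho-quinone methide during work-up.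
- *Fallback (sets out from 14, returns at 21, bypassing steps 8–11):*
  - Mono-iodination (NIS, 1.0 equiv, MeCN, 0 °C) at one of the two equivalent ortho positions should give methyl 3-(4-hydroxy-3-iodo-2,6-diisopropoxyphenyl)-4-methoxybenzoate F6.
  - Carbonylative Sonogashira annulation of F6 with 16 (PdCl2(PPh3)2 cat., CO 1 atm, Et2NH, DMF, 60 °C) uses no organometallic nucleophile. It builds ynone 19 in the flask, and the amine carries it through 20 to 21.

**Further compounds**
F1 | step 6 | 4-(benzyloxy)-2,6-diisopropoxybenzoic acid | OC(=O)c1c(OC(C)C)cc(OCc2ccccc2)cc1OC(C)C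
F2 | step 6 | 5-(benzyloxy)-2-iodo-1,3-diisopropoxybenzene | Ic1c(OC(C)C)cc(OCc2ccccc2)cc1OC(C)C
F3 | step 4 | 2-[4-(benzyloxy)-2,6-diisopropoxyphenyl]acetonitrile | N#CCc1c(OC(C)C)cc(OCc2ccccc2)cc1OC(C)C
F4 | step 4 | methyl 2-[4-(benzyloxy)-2,6-diisopropoxyphenyl]acetimidate hydrochloride | Cl.COC(=N)Cc1c(OC(C)C)cc(OCc2ccccc2)cc1OC(C)C
F5 | step 4 | 5-(benzyloxy)-1,3-diisopropoxy-2-(2,2,2-trimethoxyethyl)benzene | COC(OC)(OC)Cc1c(OC(C)C)cc(OCc2ccccc2)cc1OC(C)C
F6 | step 9 | methyl 3-(4-hydroxy-3-iodo-2,6-diisopropoxyphenyl)-4-methoxybenzoate | COC(=O)c1ccc(OC)c(-c2c(OC(C)C)cc(O)c(I)c2OC(C)C)c1
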